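(The numbers are assumed; the result is computed.)

You want to know what share of the charge stands as target after the hour.

solid substrate 0.36 M; time 1.0 h

1. which holds at 1.0 h: what has brought the reaction to rest, or that it has not come to rest (for what has run out or reacted, a solid counts together with what of it has only dissolved) (forward and back rates have come level / all of the solid substrate has reacted / it is still moving)
2. part of the solid substrate that has turned into other species by 1.0 h (what has only dissolved does not count)
3. the target standing at 1.0 h, as a percentage of the solid substrate charged
4. the isomer of the product C standing at 1.0 h, as a percentage of the solid substrate charged

- given per volume of solution although it is solid: solid substrate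
- at the start none of the solid substrate is in solution
- what has only dissolved of solid substrate counts as not reacted
- the reaction counts as stopped when no species that holds the solid substrate changes by six tenths of a point or more over the second half of the time
- run time (flask): 1.0 h

    starting material ⇌ target (K1 = 0.60, k1 = 0.028 s⁻¹)
    target ⇌ isomer of the product A (K2 = 0.086, k2 = 0.011 s⁻¹)
    isomer of the product A ⇌ isomer of the product B (K3 = 0.53, k3 = 0.076 s⁻¹)
    isomer of the product B ⇌ starting material (k4 = 0.011 s⁻¹)
    solid substrate ⇌ starting material, rate k5*(cs5 - [starting material]) while solid is left; crystals form when [starting material] > cs5 (cs5 = 0.25 M, k5 = 0.17 s⁻¹)
    target ⇌ isomer of the product C (K6 = 1.7, k6 = 0.0057 s⁻¹)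

In solution, starting material, target, isomer of the product A and isomer of the product B form a closed ring, and the target also branches to the isomer of the product C. Every step runs both ways, so follow one molecule: once the steps are level, its chance of being in a form is that form's weight over the sum of weights. Give starting material weight one; then the target weighs 0.60, the isomer of the product C 1.02, the isomer of the product A 0.0516 and the isomer of the product B 0.0273.

Against starting material alone, the target's share is 37.5 %. Adding the branch tightens this upper bound to 22.9 %. For a lower bound, count the isomer of the product B as heavy as the isomer of the product A, which overstates it since 0.53 is below one; that gives 22.0 %.

The exact sum is 2.70: this is the holding number, the dissolved forms together at rest per unit of starting material in solution. My target share is therefore 22.2 %, a case of thermodynamic control. This needs two checks. The solution can hold 0.675 M at saturation, more than the 0.36 M charged, so I expect no solid at rest. The branch's return alone has a half-life of 3.45 min, far shorter than the hour, so I expect the flask to be level.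

The forecast gives forward and back rates have come level, conversion 62.95 %, target 22.23 % and isomer of the product C 37.79 %: “so equilibrium is fully reached”. Its target lies below my upper bound and above my lower one.

The simulation gives forward and back rates have come level, conversion 62.9 %, target 22.2 % and isomer of the product C 37.8 %.

This flask is at rest: the largest change over the second half is 0 percentage points, and after 10.0 h it reads conversion 62.9 %, target 22.2 % and isomer of the product C 37.8 %. The holding number puts 37.0 % at starting material, and the flask shows 37.1 %. The neighbour flask with 0.90 M lies above the 0.675 M the solution can hold. Reckoned with starting material at its solubility, its target is 16.7 %, and it reads 16.7 %, with 25.0 % still solid at 1.00 h.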